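The cyclohexane is read as a masked β-keto ester: C6 (the methylidene carbon) as a ketone, the first side-chain carbon as an ester on C1, and quaternary C2 as the tertiary cation of isobutene. One Lewis-acid operation on acyclic methyl 3-oxopent-4-enoate and isobutene (ene addition, then capture of the cation by the enol) forms the ring bonds C3–C4 and C1–C2 and gives methyl 2,2-dimethyl-6-oxocyclohexane-1-carboxylate. Hydroxylation then sets C1; the dioxane is built from a chiral epoxide by perhydrolysis and peroxide SN2 closure; a Julia–Kocienski union, diimide reduction and a late methylenation complete the target.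

Key step: step 1

Remark: 1 is assumed purchasable and is distilled before use; the ring CH–O carbon made in step 3 is carried as a mixture of epimers (6–9, 22–24) because step 19 oxidises it.

Step 1
Reactants: 1 methyl 3-oxopent-4-enoate; 2 2-methylpropene
Product: 4 methyl 2,2-dimethyl-6-oxocyclohexane-1-carboxylate (racemic), via methyl 7-methyl-3-oxooct-7-enoate 3 (not isolated)
Conditions: SnCl4 (1.1 equiv), CH2Cl2, −78 °C; then 2 (3 equiv), −78 → 0 °C
Reagents that add atoms: none
Why: Proposed new method: SnCl4 chelates the β-keto ester of 1 and makes its vinyl ketone a strong enophile, so that isobutene adds through its CH2 terminus in an ene reaction (bond C3–C4) to give 3; the acidic chelate then protonates the 1,1-disubstituted alkene of 3 to the tertiary cation, which the enol carbon C1 of the β-keto ester captures (bond C1–C2). The closest known reaction types are the Lewis acid-promoted ene reaction of vinyl ketones with 1,1-disubstituted alkenes and the SnCl4-mediated cation–enol cyclisation of olefinic β-keto esters; running them as one cascade has no precedent. The ring closes in a 6-(enolendo)-exo-trig mode. The only new stereocentre, C1, is an enolisable β-keto ester carbon and is left racemic, to be set in step 2. The step needs Markovnikov regiochemistry (isobutene CH2 to the enone terminus, tertiary cation to C1), C- rather than O-capture of the cation, and no oligomerisation of isobutene; the first follows from the cation stabilities, the second from reversible O-alkylation (the dihydropyran reionises under SnCl4, the C–C bond does not), the third from low temperature and slow addition to the preformed chelate.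

Step 2
Reactants: 4 methyl 2,2-dimethyl-6-oxocyclohexane-1-carboxylate
Product: 5 methyl (1S)-1-hydroxy-2,2-dimethyl-6-oxocyclohexane-1-carboxylate
Conditions: Ni(ClO4)2·6H2O (10 mol %), (R,R)-DBFOX/Ph (11 mol %), 2-(phenylsulfonyl)-3-phenyloxaziridine, 4 Å MS, CH2Cl2, rt
Reagents that add atoms: 2-(phenylsulfonyl)-3-phenyloxaziridine, O=S(=O)(N1OC1c1ccccc1)c1ccccc1
Why: Catalytic enantioselective α-hydroxylation of a β-keto ester, in which the chiral bis(oxazoline) nickel enolate shields one face so that the oxaziridine oxygen should be delivered to give the (S)-alcohol under catalyst control (the ligand antipode is used if the sense proves reversed).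

Step 3
Reactants: 5 methyl (1S)-1-hydroxy-2,2-dimethyl-6-oxocyclohexane-1-carboxylate
Product: 6 (1R)-1-(hydroxymethyl)-6,6-dimethylcyclohexane-1,2-diol (mixture of C2 epimers)
Conditions: LiAlH4, THF, 0 °C → rt; Rochelle salt
Reagents that add atoms: none
Why: Hydride reduction of ester and ketone gives the triol; C1 has no acidic hydrogen and is untouched, and the new carbinol centre C2 is formed without control because it is oxidised again in step 19.

Step 4
Reactants: 6 (1R)-1-(hydroxymethyl)-6,6-dimethylcyclohexane-1,2-diol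
Product: 7 (1S)-6,6-dimethyl-1-{[(1-phenyl-1H-tetrazol-5-yl)sulfanyl]methyl}cyclohexane-1,2-diol (mixture of C2 epimers)
Conditions: 1-phenyl-1H-tetrazole-5-thiol, PPh3, DIAD, THF, 0 °C → rt
Reagents that add atoms: 1-phenyl-1H-tetrazole-5-thiol, Sc1nnnn1-c1ccccc1
Why: Mitsunobu thioetherification is selective for the only primary hydroxyl, and a spiro-epoxide formed by neighbouring-group closure would be opened by the thiolate at the same CH2, so C1 is unchanged.

Step 5
Reactants: 7 (1S)-6,6-dimethyl-1-{[(1-phenyl-1H-tetrazol-5-yl)sulfanyl]methyl}cyclohexane-1,2-diol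
Product: 8 5-({[(1S)-2,2-dimethyl-1,6-bis(triethylsilyloxy)cyclohexyl]methyl}sulfanyl)-1-phenyl-1H-tetrazole (mixture of C6 epimers)
Conditions: Et3SiOTf (2.5 equiv), 2,6-lutidine, CH2Cl2, 0 °C → rt
Reagents that add atoms: triethylsilyl trifluoromethanesulfonate, CC[Si](CC)(CC)OS(=O)(=O)C(F)(F)F
Why: Silyl triflate silylation protects the secondary and the hindered tertiary hydroxyl, so that no alkoxide can attack the tetrazole (Smiles-type) or quench the sulfone carbanion in step 16.

Step 6
Reactants: 8 5-({[(1S)-2,2-dimethyl-1,6-bis(triethylsilyloxy)cyclohexyl]methyl}sulfanyl)-1-phenyl-1H-tetrazole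
Product: 9 5-({[(1S)-2,2-dimethyl-1,6-bis(triethylsilyloxy)cyclohexyl]methyl}sulfonyl)-1-phenyl-1H-tetrazole (mixture of C6 epimers)
Conditions: mCPBA (2.5 equiv), NaHCO3, CH2Cl2, 0 °C → rt
Reagents that add atoms: 3-chloroperoxybenzoic acid, OOC(=O)c1cccc(Cl)c1
Why: Peracid oxidation of the sulfide to the sulfone by two oxygen transfers, with no alkene or other oxidisable group present.

Step 7
Reactants: 10 [(2R)-2-methyloxiran-2-yl]methanol
Product: 11 (2S)-2-methylhex-5-ene-1,2-diol
Conditions: allylMgBr (2.5 equiv), CuI (10 mol %), THF, −30 → 0 °C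
Reagents that add atoms: allylmagnesium bromide, C=CC[Mg]Br
Why: Copper-catalysed Grignard opening of the epoxide at its unsubstituted CH2 (SN2) breaks no bond at the quaternary stereocentre, so the configuration of 10 is carried into the diol.

Step 8
Reactants: 11 (2S)-2-methylhex-5-ene-1,2-diol
Product: 12 (2S)-2-(but-3-en-1-yl)-2-methyloxirane
Conditions: NaH (2.2 equiv), 1-(p-toluenesulfonyl)imidazole, THF, 0 °C → rt
Reagents that add atoms: none
Why: One-pot selective sulfonylation of the primary hydroxyl and Williamson closure by the tertiary alkoxide (3-exo-tet) moves the epoxide to the other CH2 with retention at the stereocentre.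

Step 9
Reactants: 12 (2S)-2-(but-3-en-1-yl)-2-methyloxirane
Product: 13 3-[(2S)-2-methyloxiran-2-yl]propanal
Conditions: O3, CH2Cl2, −78 °C; then Me2S
Reagents that add atoms: ozone, [O-][O+]=O
Why: Ozonolysis with reductive work-up cleaves the only alkene to the aldehyde, the epoxide being inert to ozone.

Step 10
Reactants: 13 3-[(2S)-2-methyloxiran-2-yl]propanal
Product: 14 (3R,4R)-3-methyl-6-[(2S)-2-methyloxiran-2-yl]hex-1-en-4-ol
Conditions: diisopropyl (R,R)-tartrate (Z)-crotylboronate, 4 Å MS, toluene, −78 °C; then aq. NaHCO3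
Reagents that add atoms: diisopropyl (4R,5R)-2-[(2Z)-but-2-en-1-yl]-1,3,2-dioxaborolane-4,5-dicarboxylate, CC(C)OC(=O)[C@@H]1OB(C/C=C\C)O[C@H]1C(=O)OC(C)C
Why: Roush crotylboration through a chair six-membered transition state, in which the Z geometry of the reagent gives the 3,4-syn relationship and the (R,R)-tartrate directs attack on the Si face of the aldehyde (reagent control), with no Lewis acid that would open the epoxide.

Step 11
Reactants: 14 (3R,4R)-3-methyl-6-[(2S)-2-methyloxiran-2-yl]hex-1-en-4-ol
Product: 15 (3R,4R)-3-methyl-6-[(2S)-2-methyloxiran-2-yl]hex-1-en-4-yl methanesulfonate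
Conditions: MsCl, Et3N, CH2Cl2, 0 °C
Reagents that add atoms: methanesulfonyl chloride, CS(=O)(=O)Cl
Why: Sulfonylation of the secondary alcohol with retention at C4 turns it into a leaving group, and the epoxide is stable to the amine base.

Step 12
Reactants: 15 (3R,4R)-3-methyl-6-[(2S)-2-methyloxiran-2-yl]hex-1-en-4-yl methanesulfonate
Product: 17 [(3R,6S)-6-[(2R)-but-3-en-2-yl]-3-methyl-1,2-dioxan-3-yl]methanol, via hydroperoxy mesylate 16 (not isolated)
Conditions: H2O2 (ethereal), H3PMo12O40 (5 mol %), Et2O, rt; then CsOH·H2O, DMF, 0 °C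
Reagents that add atoms: hydrogen peroxide, OO
Why: Phosphomolybdic acid-catalysed perhydrolysis should open the 2,2-disubstituted epoxide at its tertiary carbon with inversion, and the caesium peroxide of 16 then displaces the mesylate in a 6-exo-tet SN2 closure with inversion, so that both dioxane stereocentres follow from centres fixed in 10 and in step 10, the more acidic alpha-effect hydroperoxide reacting in preference to the primary hydroxyl.

Step 13
Reactants: 17 [(3R,6S)-6-[(2R)-but-3-en-2-yl]-3-methyl-1,2-dioxan-3-yl]methanol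
Product: 19 (2S)-2-[(3S,6R)-6-(hydroxymethyl)-6-methyl-1,2-dioxan-3-yl]propanoic acid, via dioxanyl propanal 18 (not isolated)
Conditions: O3, CH2Cl2/MeOH, −78 °C; Me2S; then NaClO2, NaH2PO4, 2-methylbut-2-ene, t-BuOH/H2O, 0 °C
Reagents that add atoms: ozone, [O-][O+]=O; sodium chlorite, [Na+].[O-]Cl=O
Why: Ozonolysis of the vinyl group and immediate Pinnick oxidation at buffered pH unmask the carboxyl without base, which spares the alpha stereocentre and the beta-peroxy linkage from epimerisation and elimination, the dialkyl peroxide and the primary alcohol being inert to both oxidants.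

Step 14
Reactants: 19 (2S)-2-[(3S,6R)-6-(hydroxymethyl)-6-methyl-1,2-dioxan-3-yl]propanoic acid
Product: 20 methyl (2S)-2-[(3S,6R)-6-(hydroxymethyl)-6-methyl-1,2-dioxan-3-yl]propanoate
Conditions: Me3SiCHN2, MeOH/toluene, 0 °C
Reagents that add atoms: trimethylsilyldiazomethane, C[Si](C)(C)C=[N+]=[N-]
Why: Esterification with the diazoalkane methylates only the carboxylic acid under neutral conditions.

Step 15
Reactants: 20 methyl (2S)-2-[(3S,6R)-6-(hydroxymethyl)-6-methyl-1,2-dioxan-3-yl]propanoate
Product: 21 methyl (2S)-2-[(3S,6R)-6-formyl-6-methyl-1,2-dioxan-3-yl]propanoate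
Conditions: Dess–Martin periodinane, NaHCO3, CH2Cl2, 0 °C → rt
Reagents that add atoms: none
Why: Dess–Martin oxidation of the primary alcohol gives an aldehyde with a quaternary alpha carbon, which cannot enolise and is configurationally safe.

Step 16
Reactants: 9 5-({[(1S)-2,2-dimethyl-1,6-bis(triethylsilyloxy)cyclohexyl]methyl}sulfonyl)-1-phenyl-1H-tetrazole; 21 methyl (2S)-2-[(3S,6R)-6-formyl-6-methyl-1,2-dioxan-3-yl]propanoate
Product: 22 methyl (2S)-2-[(3S,6R)-6-{(E)-2-[(1S)-2,2-dimethyl-1,6-bis(triethylsilyloxy)cyclohexyl]ethenyl}-6-methyl-1,2-dioxan-3-yl]propanoate (mixture of cyclohexane C6 epimers)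
Conditions: 9, KN(SiMe3)2, DME, −78 °C; then 21, −78 °C → rt
Reagents that add atoms: none
Why: Julia–Kocienski olefination, in which the sulfone carbanion adds to the aldehyde at −78 °C faster than it deprotonates the ester, and Smiles rearrangement with loss of SO2 and the tetrazolate gives the alkene, whose geometry is irrelevant because step 18 reduces it.

Step 17
Reactants: 22 methyl (2S)-2-[(3S,6R)-6-{(E)-2-[(1S)-2,2-dimethyl-1,6-bis(triethylsilyloxy)cyclohexyl]ethenyl}-6-methyl-1,2-dioxan-3-yl]propanoate
Product: 23 methyl (2S)-2-[(3S,6R)-6-{(E)-2-[(1S)-1,6-dihydroxy-2,2-dimethylcyclohexyl]ethenyl}-6-methyl-1,2-dioxan-3-yl]propanoate (mixture of cyclohexane C6 epimers)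
Conditions: Bu4NF, AcOH, THF, rt
Reagents that add atoms: none
Why: Fluoride-mediated desilylation, buffered with acetic acid to spare the ester alpha centre and the peroxide, frees both hydroxyls and lowers the steric shielding of the alkene before its reduction.

Step 18
Reactants: 23 methyl (2S)-2-[(3S,6R)-6-{(E)-2-[(1S)-1,6-dihydroxy-2,2-dimethylcyclohexyl]ethenyl}-6-methyl-1,2-dioxan-3-yl]propanoate
Product: 24 methyl (2S)-2-[(3S,6R)-6-{2-[(1S)-1,6-dihydroxy-2,2-dimethylcyclohexyl]ethyl}-6-methyl-1,2-dioxan-3-yl]propanoate (mixture of cyclohexane C6 epimers)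
Conditions: KO2CN=NCO2K, AcOH, MeOH/CH2Cl2, 0 °C → rt, repeated charges
Reagents that add atoms: none
Why: Diimide reduction (concerted syn transfer of H2 from HN=NH) saturates an alkene without cleaving the O–O bond, and this alkene is the only C=C present because the future methylidene carbon is still a carbinol.

Step 19
Reactants: 24 methyl (2S)-2-[(3S,6R)-6-{2-[(1S)-1,6-dihydroxy-2,2-dimethylcyclohexyl]ethyl}-6-methyl-1,2-dioxan-3-yl]propanoate
Product: 25 methyl (2S)-2-[(3S,6R)-6-{2-[(1S)-1-hydroxy-2,2-dimethyl-6-oxocyclohexyl]ethyl}-6-methyl-1,2-dioxan-3-yl]propanoate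
Conditions: Dess–Martin periodinane, NaHCO3, CH2Cl2, 0 °C → rt
Reagents that add atoms: none
Why: Dess–Martin oxidation converts the secondary alcohol into the ketone and so removes the stereorandom centre of step 3, the tertiary alcohol and the peroxide being inert.

Step 20
Reactants: 25 methyl (2S)-2-[(3S,6R)-6-{2-[(1S)-1-hydroxy-2,2-dimethyl-6-oxocyclohexyl]ethyl}-6-methyl-1,2-dioxan-3-yl]propanoate
Product: 26 methyl (2S)-2-[(3S,6R)-6-{2-[(1S)-1-hydroxy-2,2-dimethyl-6-methylidenecyclohexyl]ethyl}-6-methyl-1,2-dioxan-3-yl]propanoate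
Conditions: Ph3PCH3Br, KOtBu (3 equiv each), THF, 0 °C → rt
Reagents that add atoms: methyltriphenylphosphonium bromide, C[P+](c1ccccc1)(c1ccccc1)c1ccccc1.[Br-]
Why: Wittig methylenation with excess ylide (the first equivalent deprotonates the tertiary hydroxyl) installs the exocyclic methylene, the ketone reacting much faster than the methyl ester and no enolisable stereocentre lying alpha to the reacting carbonyl.

Compound list
1 | methyl 3-oxopent-4-enoate | C=CC(=O)CC(=O)OC | starting material
2 | 2-methylpropene (isobutene) | CC(C)=C | starting material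
3 | methyl 7-methyl-3-oxooct-7-enoate | C=C(C)CCCC(=O)CC(=O)OC | intermediate
4 | methyl 2,2-dimethyl-6-oxocyclohexane-1-carboxylate (racemic) | CC1(C)CCCC(=O)C1C(=O)OC | intermediate
5 | methyl (1S)-1-hydroxy-2,2-dimethyl-6-oxocyclohexane-1-carboxylate | O=C1CCCC(C)(C)[C@@]1(O)C(=O)OC | intermediate
6 | (1R)-1-(hydroxymethyl)-6,6-dimethylcyclohexane-1,2-diol (C2 epimers) | OC1CCCC(C)(C)[C@@]1(O)CO | intermediate
7 | (1S)-6,6-dimethyl-1-{[(1-phenyl-1H-tetrazol-5-yl)sulfanyl]methyl}cyclohexane-1,2-diol (C2 epimers) | OC1CCCC(C)(C)[C@@]1(O)CSc1nnnn1-c1ccccc1 | intermediate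
8 | 5-({[(1S)-2,2-dimethyl-1,6-bis(triethylsilyloxy)cyclohexyl]methyl}sulfanyl)-1-phenyl-1H-tetrazole (C6 epimers) | CC[Si](CC)(CC)OC1CCCC(C)(C)[C@@]1(O[Si](CC)(CC)CC)CSc1nnnn1-c1ccccc1 | intermediate
9 | 5-({[(1S)-2,2-dimethyl-1,6-bis(triethylsilyloxy)cyclohexyl]methyl}sulfonyl)-1-phenyl-1H-tetrazole (C6 epimers) | CC[Si](CC)(CC)OC1CCCC(C)(C)[C@@]1(O[Si](CC)(CC)CC)CS(=O)(=O)c1nnnn1-c1ccccc1 | intermediate
10 | [(2R)-2-methyloxiran-2-yl]methanol | OC[C@]1(C)CO1 | starting material
11 | (2S)-2-methylhex-5-ene-1,2-diol | OC[C@](O)(C)CCC=C | intermediate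
12 | (2S)-2-(but-3-en-1-yl)-2-methyloxirane | C1O[C@@]1(C)CCC=C | intermediate
13 | 3-[(2S)-2-methyloxiran-2-yl]propanal | C1O[C@@]1(C)CCC=O | intermediate
14 | (3R,4R)-3-methyl-6-[(2S)-2-methyloxiran-2-yl]hex-1-en-4-ol | C1O[C@@]1(C)CC[C@H]([C@H](C)C=C)O | intermediate
15 | (3R,4R)-3-methyl-6-[(2S)-2-methyloxiran-2-yl]hex-1-en-4-yl methanesulfonate | C1O[C@@]1(C)CC[C@H]([C@H](C)C=C)OS(C)(=O)=O | intermediate
16 | (3R,4R,7R)-7-hydroperoxy-8-hydroxy-3,7-dimethyloct-1-en-4-yl methanesulfonate | OC[C@@](OO)(C)CC[C@H]([C@H](C)C=C)OS(C)(=O)=O | intermediate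
17 | [(3R,6S)-6-[(2R)-but-3-en-2-yl]-3-methyl-1,2-dioxan-3-yl]methanol | OC[C@@]1(C)CC[C@@H]([C@H](C)C=C)OO1 | intermediate
18 | (2S)-2-[(3S,6R)-6-(hydroxymethyl)-6-methyl-1,2-dioxan-3-yl]propanal | OC[C@@]1(C)CC[C@@H]([C@H](C)C=O)OO1 | intermediate
19 | (2S)-2-[(3S,6R)-6-(hydroxymethyl)-6-methyl-1,2-dioxan-3-yl]propanoic acid | OC[C@@]1(C)CC[C@@H]([C@H](C)C(=O)O)OO1 | intermediate
20 | methyl (2S)-2-[(3S,6R)-6-(hydroxymethyl)-6-methyl-1,2-dioxan-3-yl]propanoate | OC[C@@]1(C)CC[C@@H]([C@H](C)C(=O)OC)OO1 | intermediate
21 | methyl (2S)-2-[(3S,6R)-6-formyl-6-methyl-1,2-dioxan-3-yl]propanoate | O=C[C@@]1(C)CC[C@@H]([C@H](C)C(=O)OC)OO1 | intermediate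
22 | methyl (2S)-2-[(3S,6R)-6-{(E)-2-[(1S)-2,2-dimethyl-1,6-bis(triethylsilyloxy)cyclohexyl]ethenyl}-6-methyl-1,2-dioxan-3-yl]propanoate (cyclohexane C6 epimers) | CC[Si](CC)(CC)OC1CCCC(C)(C)[C@@]1(O[Si](CC)(CC)CC)/C=C/[C@@]1(C)CC[C@@H]([C@H](C)C(=O)OC)OO1 | intermediate
23 | methyl (2S)-2-[(3S,6R)-6-{(E)-2-[(1S)-1,6-dihydroxy-2,2-dimethylcyclohexyl]ethenyl}-6-methyl-1,2-dioxan-3-yl]propanoate (cyclohexane C6 epimers) | OC1CCCC(C)(C)[C@@]1(O)/C=C/[C@@]1(C)CC[C@@H]([C@H](C)C(=O)OC)OO1 | intermediate
24 | methyl (2S)-2-[(3S,6R)-6-{2-[(1S)-1,6-dihydroxy-2,2-dimethylcyclohexyl]ethyl}-6-methyl-1,2-dioxan-3-yl]propanoate (cyclohexane C6 epimers) | OC1CCCC(C)(C)[C@@]1(O)CC[C@@]1(C)CC[C@@H]([C@H](C)C(=O)OC)OO1 | intermediate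
25 | methyl (2S)-2-[(3S,6R)-6-{2-[(1S)-1-hydroxy-2,2-dimethyl-6-oxocyclohexyl]ethyl}-6-methyl-1,2-dioxan-3-yl]propanoate | O=C1CCCC(C)(C)[C@@]1(O)CC[C@@]1(C)CC[C@@H]([C@H](C)C(=O)OC)OO1 | intermediate
26 | methyl (2S)-2-[(3S,6R)-6-{2-[(1S)-1-hydroxy-2,2-dimethyl-6-methylidenecyclohexyl]ethyl}-6-methyl-1,2-dioxan-3-yl]propanoate | C=C1CCCC(C)(C)[C@@]1(O)CC[C@@]1(C)CC[C@@H]([C@H](C)C(=O)OC)OO1 | target

Total step count: 20. Longest linear sequence: 14 steps (steps 7 to 15, then 16 to 20); the ring branch (steps 1 to 6) joins at step 16.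

Steps most likely to fail

Step 1 (Proposed new method). The cascade may be outrun by cationic oligomerisation of isobutene or polymerisation of 1, or it may stall after the ene addition or after capture of the cation at oxygen. The fallback uses known chemistry in two separate operations and sets out from 1: TiCl4-mediated Sakurai conjugate addition of methallyltrimethylsilane (CH2Cl2, −78 °C) gives 3, now isolated, and SnCl4 in CH2Cl2 (0 °C → rt) then effects the known cation–enol cyclisation of this olefinic β-keto ester, coming back to the route at 4. This fallback makes no compound outside the list (F0).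

Step 12. The peroxide anion may act as a base rather than a nucleophile, eliminating the hindered secondary mesylate towards the allylic position, or the primary alkoxide may close a tetrahydropyran instead. The fallback avoids SN2 at this carbon and sets out from 13: Wittig olefination with methyl 2-(triphenylphosphoranylidene)propanoate gives methyl (2E)-2-methyl-5-[(2S)-2-methyloxiran-2-yl]pent-2-enoate F1; the same H3PMo12O40-catalysed perhydrolysis gives methyl (2E,6R)-6-hydroperoxy-7-hydroxy-2,6-dimethylhept-2-enoate F2; Et2NH in CF3CH2OH then closes the dioxane by intramolecular peroxy-Michael addition and comes back to the route at 20, bypassing steps 10, 11, 13 and 14. The two centres formed in that closure are not reagent-controlled, so the required diastereomer of 20 would have to be separated by chromatography.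

Step 18. Hydrogen transfer to an alkene flanked by two fully substituted carbons may be so slow that disproportionation of diimide consumes the reagent first. The fallback replaces the uncatalysed transfer by a hydroxyl-directed homogeneous hydrogenation and sets out from 23: [Ir(cod)(PCy3)(py)]PF6 under H2 (1 atm) in CH2Cl2, with the tertiary allylic hydroxyl binding the cationic iridium centre and delivering H2 to the hindered alkene, coming back to the route at 24. The tolerance of the O–O bond to this catalyst would have to be secured by short reaction time; the fallback makes no compound outside the list (F0).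

Further compounds
F0 | step 1 | none | none
F1 | step 12 | methyl (2E)-2-methyl-5-[(2S)-2-methyloxiran-2-yl]pent-2-enoate | C1O[C@@]1(C)CC/C=C(\C)C(=O)OC
F2 | step 12 | methyl (2E,6R)-6-hydroperoxy-7-hydroxy-2,6-dimethylhept-2-enoate | OC[C@@](OO)(C)CC/C=C(\C)C(=O)OC
F0 | step 18 | none | none
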